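A direct plan would build the ring as a tetronic acid: asymmetric hydrogenation of the β-keto ester A1 (methyl 3-oxohexanoate), silyl protection and saponification, O-acylation to the 2-acyloxyacrylate A2, and Dieckmann closure of C3–C4 to the 5-methylidene tetronic acid A3.
It would then tether a hydrosilane to O4, close the fused oxasilole A4 by iridium-catalysed dehydrogenative silylation of the exocyclic C–H bond, open it by iododesilylation to the E-iodide, exchange the C4 hydroxyl for bromine and remove the silyl ether: ten steps in one line from A1.
Weakest: the dehydrogenative C–H silylation to A4 would have no precedent on an enol lactone, would compete with hydrosilylation and transfer hydrogenation of the methylene group, and would run on a hydrolytically labile vinylogous silyl ester that cannot be purified, yet the whole E geometry would rest on it.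
Weak: the Dieckmann closure to A3 would have to outrun β-elimination of the silyloxy group and oligomerisation of the acrylate, and it is the reason for silylation, saponification and a final desilylation, three steps that would build nothing.
Weak: the late exchange of the C4 hydroxyl for bromine would expose the light- and acid-sensitive iodomethylidene compound to a bromoiminium salt at the point where most material has been invested.

**Retrosynthetic overview**
The target is read as a buta-1,3-diyne that has undergone two anti additions: the C3=C4(Br) bond inside the furanone ring and the exocyclic C5=C6(I) bond are the two former triple bonds.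
Last disconnection: O1–C5 and C6–I together, by anti iodolactonization of an acyclic (E)-3-bromo-2-(1-hydroxybutyl)pent-2-en-4-ynoic acid; the only ring closes in the final step and the (5E) geometry follows from the mechanism.
Before that: C3–C2 and C4–Br, by hydroxyl-directed anti addition of an ethenyl Grignard reagent and then bromine across the carbinol-bearing triple bond of a silyl-capped diynol; the ethenyl group is later cut down to the carboxyl carbon C2. C1' comes from asymmetric transfer hydrogenation of the diynone made from bis(silyl)butadiyne and butanoyl chloride.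
This avoids the tetronic acid, the tethered C–H silylation and the late OH→Br exchange, and needs no protecting group on the C1' hydroxyl: bromine enters when the alkene is made, iodine when the ring closes.

Key step: step 5

Step 1
Reactants: 1 1,4-bis(trimethylsilyl)buta-1,3-diyne; 2 butanoyl chloride
Product: 3 8-(trimethylsilyl)octa-5,7-diyn-4-one
Conditions: AlCl3 (1.1 equiv), CH2Cl2, 0 °C
Reagents that add atoms: none
Why: Friedel–Crafts-type acylative ipso-desilylation of a silylalkyne, in which the acylium ion attacks one silyl-bearing terminus, the β-silyl-stabilised vinyl cation loses the silyl group, and the electron-poor diynone formed should resist a second acylation.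

Step 2
Reactants: 3 8-(trimethylsilyl)octa-5,7-diyn-4-one
Product: 4 (4R)-8-(trimethylsilyl)octa-5,7-diyn-4-ol
Conditions: Ru[(R,R)-TsDPEN](p-cymene) (preformed amido complex, 1 mol%), i-PrOH, rt
Reagents that add atoms: none
Why: Noyori asymmetric transfer hydrogenation of an alkynyl ketone, in which the (R,R)-diamine ligand should deliver hydride to the face that gives the (R)-propargylic alcohol (the sense known for alkynyl alkyl ketones) and so sets C1' without reducing the diyne or cleaving the silyl group.

Step 3
Reactants: 4 (4R)-8-(trimethylsilyl)octa-5,7-diyn-4-ol; 5 ethenylmagnesium chloride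
Product: 7 (4R,5Z)-6-bromo-5-ethenyl-8-(trimethylsilyl)oct-5-en-7-yn-4-ol, via oxamagnesole chelate 6 (not isolated)
Conditions: 5 (4 equiv), THF, 65 °C; then NBS, THF, −78 to 0 °C; aq. NH4Cl
Reagents that add atoms: N-bromosuccinimide, O=C1CCC(=O)N1Br
Why: Hydroxyl-directed anti-carbomagnesiation of a propargylic alcohol, in which the magnesium alkoxide should guide the ethenyl group to the alkyne carbon next to the carbinol and hold the new C–Mg bond at the distal carbon in a five-membered chelate (stabilised by the adjacent alkynyl group), so that brominolysis with retention places Br cis to C1' and the ethenyl group cis to the silylalkyne, with C1' untouched.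

Step 4
Reactants: 7 (4R,5Z)-6-bromo-5-ethenyl-8-(trimethylsilyl)oct-5-en-7-yn-4-ol
Product: 9 (2E)-3-bromo-2-[(1R)-1-hydroxybutyl]-5-(trimethylsilyl)pent-2-en-4-ynoic acid, via silylated enynal 8 (not isolated)
Conditions: O3 (1.05 equiv), MeCN/H2O (9:1), −10 °C; then NaClO2, H2O, 0 °C to rt; work-up at pH 3
Reagents that add atoms: ozone, [O-][O+]=O; water, O; sodium chlorite, [Na+].[O-]Cl=O
Why: Ozonolysis in aqueous acetonitrile should cleave only the monosubstituted, most electron-rich C=C bond directly to the aldehyde (the bromo- and alkynyl-substituted alkene and the silylalkyne are far less reactive towards ozone), and chlorite oxidation in the same flask (Pinnick-type, with the hydrogen peroxide formed acting as hypochlorite scavenger) should give the acid without change of the alkene geometry.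

Step 5
Reactants: 9 (2E)-3-bromo-2-[(1R)-1-hydroxybutyl]-5-(trimethylsilyl)pent-2-en-4-ynoic acid
Product: 11 (5E)-4-bromo-3-[(1R)-1-hydroxybutyl]-5-(iodomethylidene)furan-2(5H)-one, via desilylated enynoic acid 10 (not isolated)
Conditions: K2CO3 (2.2 equiv), MeOH, 0 °C; evaporation; then I2 (1.2 equiv), MeCN/H2O, 0 °C, dark; aq. Na2S2O3
Reagents that add atoms: iodine, II
Why: Carbonate in methanol should first cleave the alkynyl C–Si bond and leave the potassium carboxylate of 10; iodine then forms an iodonium ion on the terminal triple bond, and the carboxylate, held cis to the alkyne by the C3=C4 geometry set in step 3, attacks the internal carbon C5 from the side opposite to iodine. The closest known reaction type is the iodolactonization of (Z)-2-en-4-ynoic acids and of pent-4-ynoic acids, which gives (E)-5-(iodomethylidene) lactones. The furanone ring closes in the 5-exo-dig mode through the new O1–C5 bond, and the C6–I bond forms in the same event. No stereocentre is created; the geometry of C5=C6 is controlled by the anti course of the addition, which puts O1 and iodine trans and iodine on the side of C4, as the target requires. The step needs 5-exo over 6-endo closure, which the terminal alkyne should secure because the positive charge of the iodonium ion sits on the internal carbon, and it needs the free C1' hydroxyl to stay out, which it must because it lies on the bromine side of the alkene, trans to the alkyne. Exclusion of light and a prompt thiosulfate quench should keep the crowded E-iodide (iodine next to the C4 bromine) from isomerising.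

**Compound list**

1 | 1,4-bis(trimethylsilyl)buta-1,3-diyne | C[Si](C)(C)C#CC#C[Si](C)(C)C | starting material
2 | butanoyl chloride | CCCC(=O)Cl | starting material
3 | 8-(trimethylsilyl)octa-5,7-diyn-4-one | CCCC(=O)C#CC#C[Si](C)(C)C | intermediate
4 | (4R)-8-(trimethylsilyl)octa-5,7-diyn-4-ol | CCC[C@@H](O)C#CC#C[Si](C)(C)C | intermediate
5 | ethenylmagnesium chloride | C=C[Mg]Cl | starting material
6 | magnesium chelate (5R)-4-ethenyl-5-propyl-3-[(trimethylsilyl)ethynyl]-2,5-dihydro-1,2-oxamagnesole (Mg bridges the alkoxide O and the alkenyl carbon; not isolated) | CCC[C@H]1O[Mg]C(C#C[Si](C)(C)C)=C1C=C | intermediate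
7 | (4R,5Z)-6-bromo-5-ethenyl-8-(trimethylsilyl)oct-5-en-7-yn-4-ol (Br cis to the carbinol carbon) | CCC[C@@H](O)/C(C=C)=C(\Br)C#C[Si](C)(C)C | intermediate
8 | (2E)-3-bromo-2-[(1R)-1-hydroxybutyl]-5-(trimethylsilyl)pent-2-en-4-ynal (not isolated) | CCC[C@@H](O)/C(C=O)=C(\Br)C#C[Si](C)(C)C | intermediate
9 | (2E)-3-bromo-2-[(1R)-1-hydroxybutyl]-5-(trimethylsilyl)pent-2-en-4-ynoic acid (carboxyl cis to the alkyne) | CCC[C@@H](O)/C(C(=O)O)=C(\Br)C#C[Si](C)(C)C | intermediate
10 | (2E)-3-bromo-2-[(1R)-1-hydroxybutyl]pent-2-en-4-ynoic acid (formed as its potassium salt; not isolated) | CCC[C@@H](O)/C(C(=O)O)=C(\Br)C#C | intermediate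
11 | (5E)-4-bromo-3-[(1R)-1-hydroxybutyl]-5-(iodomethylidene)furan-2(5H)-one | CCC[C@@H](O)C1=C(Br)/C(=C\I)OC1=O | target

Total step count: 5. Longest linear sequence: 5 steps (1 → 3 → 4 → 7 → 9 → 11).

**Steps most likely to fail**

Step 3. The Grignard reagent may add at the wrong carbon of the conjugated diyne, the enynyl magnesium intermediate may take up bromine at its remote alkyne carbon (cumulene formation), or the silyl group may be lost. Fallback: the alkene would be built by electrophilic instead of nucleophilic anti addition. Setting out from 4, iodine monobromide (CH2Cl2, −78 °C) should add anti across the carbinol-bearing triple bond, bromide entering at the alkynyl-substituted carbon that carries the positive charge, to give (4R,5E)-6-bromo-5-iodo-8-(trimethylsilyl)oct-5-en-7-yn-4-ol F1. A Stille coupling of its C–I bond with tributyl(ethenyl)stannane (Pd2(dba)3, AsPh3, CuI, DMF, rt), which proceeds with retention and should leave the C–Br bond, would come back to the route at 7.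

Step 4. Ozone may also attack the tetrasubstituted bromoalkene or the triple bond (over-oxidation), or the enal may be degraded by hypochlorite. Fallback: the carboxyl carbon would be brought in at the alcohol level, so that no C=C bond has to be cleaved. Setting out from 4, the same directed anti addition with [dimethyl(propan-2-yloxy)silyl]methylmagnesium chloride (CuI cat., THF) and NBS would give (4R,5E)-6-bromo-5-{[dimethyl(propan-2-yloxy)silyl]methyl}-8-(trimethylsilyl)oct-5-en-7-yn-4-ol F2. Tamao oxidation (H2O2, KF, KHCO3, THF/MeOH), which should also remove the alkynyl silyl group, would give (2Z,3R)-2-(1-bromoprop-2-yn-1-ylidene)hexane-1,3-diol F3. Oxidation of the primary allylic alcohol alone with TEMPO/PhI(OAc)2 would give (2E)-3-bromo-2-[(1R)-1-hydroxybutyl]pent-2-en-4-ynal F4, and NaClO2/NaH2PO4/2-methylbut-2-ene would come back to the route at 10.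

Step 5. The ring may close 6-endo to the pyranone, iodine may attack the bromine-deactivated alkyne too slowly, or iodine and light may isomerise the E-iodide. Fallback: the C–I bonds would be made first and the C–O bond second. Setting out from 10, iodine without base (CH2Cl2, dark) should add anti to the terminal alkyne to give (2E,4E)-3-bromo-2-[(1R)-1-hydroxybutyl]-4,5-diiodopenta-2,4-dienoic acid F5. A copper-catalysed intramolecular O-vinylation of the carboxylate at the internal C–I bond (CuI, N,N'-dimethylethane-1,2-diamine, Cs2CO3, toluene, 60 °C), which proceeds with retention and so keeps O1 trans to the remaining iodine, would come back to the route at 11.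

**Further compounds**

F1 | step 3 | (4R,5E)-6-bromo-5-iodo-8-(trimethylsilyl)oct-5-en-7-yn-4-ol | CCC[C@@H](O)/C(I)=C(\Br)C#C[Si](C)(C)C
F2 | step 4 | (4R,5E)-6-bromo-5-{[dimethyl(propan-2-yloxy)silyl]methyl}-8-(trimethylsilyl)oct-5-en-7-yn-4-ol | CCC[C@@H](O)/C(C[Si](C)(C)OC(C)C)=C(\Br)C#C[Si](C)(C)C
F3 | step 4 | (2Z,3R)-2-(1-bromoprop-2-yn-1-ylidene)hexane-1,3-diol | CCC[C@@H](O)/C(CO)=C(\Br)C#C
F4 | step 4 | (2E)-3-bromo-2-[(1R)-1-hydroxybutyl]pent-2-en-4-ynal | CCC[C@@H](O)/C(C=O)=C(\Br)C#C
F5 | step 5 | (2E,4E)-3-bromo-2-[(1R)-1-hydroxybutyl]-4,5-diiodopenta-2,4-dienoic acid | CCC[C@@H](O)/C(C(=O)O)=C(\Br)/C(I)=C\I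
A1 | direct plan | methyl 3-oxohexanoate | CCCC(=O)CC(=O)OC
A2 | direct plan | methyl 2-{[(3R)-3-(tert-butyldimethylsilyloxy)hexanoyl]oxy}prop-2-enoate | CCC[C@@H](O[Si](C)(C)C(C)(C)C)CC(=O)OC(=C)C(=O)OC
A3 | direct plan | 3-[(1R)-1-(tert-butyldimethylsilyloxy)butyl]-4-hydroxy-5-methylidenefuran-2(5H)-one | CCC[C@@H](O[Si](C)(C)C(C)(C)C)C1=C(O)C(=C)OC1=O
A4 | direct plan | furanone-fused 2,2-diisopropyl-1,2-oxasilole (ring C4–O–Si–C6=C5) with the (1R)-1-(tert-butyldimethylsilyloxy)butyl group at C3 | CCC[C@@H](O[Si](C)(C)C(C)(C)C)C1=C2O[Si](C(C)C)(C(C)C)C=C2OC1=O
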